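## Retrosynthetic overview

1. The target ⇒ its C5 silyl ether ⇒ cut the ring A C3'–C1 bond: cardamonin as nucleophile plus an (E)-alkenyl para-quinone methide generated in the flask; a chiral phosphoric acid sets C1 (proposed new step).
2. Quinone methide precursor (a 4-hydroxybenzylic allylic alcohol) ⇒ cross-metathesis at C2=C3 between an (R)-homoallylic silyl ether (C3–C7 plus one aryl ring) and a racemic aryl vinyl carbinol (C1–C2 plus the other aryl ring).
3. (R)-Homoallylic alcohol ⇒ Keck allylation of a 3-arylpropanal (sets C5) ⇒ methyl 3-(4-hydroxyphenyl)propanoate.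
4. Cardamonin ⇒ Claisen–Schmidt condensation of 2',4'-dihydroxy-6'-methoxyacetophenone with benzaldehyde.
5. No ring is built; all four benzene rings are bought. Order of events: chalcone, C5 centre, C2=C3 alkene, C1 centre with the aryl–C bond, desilylation.

The phosphoric acid enantiomer that leads to the (1R) centre in step 9 is assigned from the first run.

Abbreviation: TBS = tert-butyldimethylsilyl. Chain numbering: C1 is the diaryl methine, C5 the carbinol, C7 the CH2 on the second hydroxyphenyl ring. The target is (1R,5R).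

## Route

Step 1
Reactants: 1 2',4'-dihydroxy-6'-methoxyacetophenone; 2 benzaldehyde
Product: 4 cardamonin, via aldol adduct 3 (not isolated)
Conditions: KOH (50% aq., excess), EtOH, rt, 48 h; then 2 M HCl, 0 °C
Reagents that add atoms: none
Why: Claisen–Schmidt condensation; the ketone enolate adds to the non-enolisable aldehyde and aldol 3 loses water (E1cB) to the conjugated, thermodynamically favoured (E)-chalcone.

Step 2
Reactants: 5 methyl 3-(4-hydroxyphenyl)propanoate
Product: 6 methyl 3-[4-(TBS-oxy)phenyl]propanoate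
Conditions: t-BuMe2SiCl, imidazole, DMF, rt
Reagents that add atoms: tert-butyldimethylsilyl chloride, CC(C)(C)[Si](C)(C)Cl
Why: Standard imidazole-promoted silylation of a phenol; the ester is untouched.

Step 3
Reactants: 6 methyl 3-[4-(TBS-oxy)phenyl]propanoate
Product: 7 3-[4-(TBS-oxy)phenyl]propanal
Conditions: i-Bu2AlH (1.05 equiv), CH2Cl2, −78 °C; then MeOH, aq. potassium sodium tartrate
Reagents that add atoms: none
Why: Partial ester reduction; the tetrahedral aluminium hemiacetal is stable at −78 °C and releases the aldehyde only on work-up, and the aryl silyl ether is inert to the hydride.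

Step 4
Reactants: 7 3-[4-(TBS-oxy)phenyl]propanal
Product: 8 (3R)-1-[4-(TBS-oxy)phenyl]hex-5-en-3-ol
Conditions: CH2=CHCH2SnBu3 (1.2 equiv), (S)-1,1'-bi-2-naphthol (10 mol%), Ti(OiPr)4 (10 mol%), 4 Å MS, CH2Cl2, −20 °C, 72 h; then aq. NaHCO3
Reagents that add atoms: allyltributylstannane, C=CC[Sn](CCCC)(CCCC)CCCC
Why: Keck asymmetric allylation; the (S)-binaphtholate–titanium Lewis acid activates the aldehyde and exposes its Si face to the allylstannane, which sets the carbinol centre (C5 of the target) as R.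

Step 5
Reactants: 8 (3R)-1-[4-(TBS-oxy)phenyl]hex-5-en-3-ol
Product: 9 (3R)-3-(TBS-oxy)-1-[4-(TBS-oxy)phenyl]hex-5-ene
Conditions: t-BuMe2SiCl, imidazole, DMF, rt
Reagents that add atoms: tert-butyldimethylsilyl chloride, CC(C)(C)[Si](C)(C)Cl
Why: Silylation of the secondary alcohol keeps it out of the metathesis and of the acid-catalysed step 9 and makes the later substrate soluble in non-polar solvent; the stereocentre is not touched.

Step 6
Reactants: 10 4-(TBS-oxy)benzaldehyde
Product: 11 racemic 1-[4-(TBS-oxy)phenyl]prop-2-en-1-ol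
Conditions: CH2=CHMgBr, THF, −78 → 0 °C; then aq. NH4Cl
Reagents that add atoms: vinylmagnesium bromide, C=C[Mg]Br
Why: Grignard 1,2-addition to an aryl aldehyde; the racemic carbinol centre is erased in step 9, so no control is needed.

Step 7
Reactants: 9 (3R)-3-(TBS-oxy)-1-[4-(TBS-oxy)phenyl]hex-5-ene; 11 racemic 1-[4-(TBS-oxy)phenyl]prop-2-en-1-ol (2.5 equiv)
Product: 12 (1RS,2E,5R)-5-(TBS-oxy)-1,7-bis[4-(TBS-oxy)phenyl]hept-2-en-1-ol
Conditions: second-generation Hoveyda–Grubbs catalyst, [1,3-bis(2,4,6-trimethylphenyl)imidazolidin-2-ylidene]dichloro(2-isopropoxybenzylidene)ruthenium (5 mol%), 2,6-dichloro-1,4-benzoquinone (10 mol%), CH2Cl2, 40 °C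
Reagents that add atoms: none
Why: Olefin cross-metathesis between a terminal homoallylic ether and a slowly dimerising secondary allylic alcohol used in excess; the disubstituted alkene forms with thermodynamic E selectivity, the quinone additive suppresses ruthenium hydride isomerisation, and C5 is untouched.

Step 8
Reactants: 12 (1RS,2E,5R)-5-(TBS-oxy)-1,7-bis[4-(TBS-oxy)phenyl]hept-2-en-1-ol
Product: 13 (1RS,2E,5R)-5-(TBS-oxy)-1,7-bis(4-hydroxyphenyl)hept-2-en-1-ol
Conditions: Cs2CO3 (0.3 equiv), DMF/H2O (10:1), rt; pH 7 phosphate buffer; used at once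
Reagents that add atoms: none
Why: Selective aryl silyl ether cleavage; phenoxide is a far better leaving group than a secondary alkoxide, so only the two aryl silyl ethers fall, freeing the phenol needed for quinone methide formation.

Step 9
Reactants: 13 (1RS,2E,5R)-5-(TBS-oxy)-1,7-bis(4-hydroxyphenyl)hept-2-en-1-ol; 4 cardamonin (2 equiv)
Product: 15 5-O-TBS derivative of the target, via alkenyl para-quinone methide 14 (not isolated)
Conditions: 3,3'-bis(2,4,6-triisopropylphenyl)-1,1'-binaphthyl-2,2'-diyl hydrogen phosphate (10 mol%, enantiomer chosen for the 1R configuration of 15), 5 Å MS, CH2Cl2, −20 → 0 °C, 13 added over 2 h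
Reagents that add atoms: none
Why: Proposed new method: the phosphoric acid dehydrates the 4-hydroxybenzylic allylic alcohol (both C1 epimers, one molecule of water lost to the sieves) to the (E)-alkenyl para-quinone methide 14, binds its carbonyl oxygen through P–OH and the 4'-OH of cardamonin through P=O, so that C3' (flanked by two small hydroxyls and favoured by chelation-induced bond fixation, while C5' is shielded by the O-methyl) attacks the exocyclic benzylic carbon (1,6-addition, the electrophilic terminus nearest the bound oxygen) on the face left open by the triisopropylphenyl walls, setting C1 as R under catalyst control independently of the remote C5 centre, after which tautomerisation restores ring A and leaves the C2=C3 alkene E; closest known reaction type is the chiral phosphoric acid-catalysed enantioselective 1,6-conjugate (Friedel–Crafts) addition of naphthols, phenols and indoles to para-quinone methides formed in situ from 4-hydroxybenzyl alcohols, which has not been shown for an alkyl-substituted alkenyl quinone methide (1,6 against 1,8 control) or for an acylphloroglucinol-type nucleophile.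

Step 10
Reactants: 15 5-O-TBS derivative of the target
Product: 16 target
Conditions: HF·pyridine, THF/pyridine, 0 °C → rt
Reagents that add atoms: none
Why: Fluoride-driven cleavage of the last (secondary alkyl) silyl ether; buffered HF·pyridine leaves the chalcone, the phenols and both stereocentres untouched.

## Compound list

1 | 1-(2,4-dihydroxy-6-methoxyphenyl)ethan-1-one (2',4'-dihydroxy-6'-methoxyacetophenone) | CC(=O)c1c(O)cc(O)cc1OC | starting material
2 | benzaldehyde | O=Cc1ccccc1 | starting material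
3 | racemic 1-(2,4-dihydroxy-6-methoxyphenyl)-3-hydroxy-3-phenylpropan-1-one (aldol adduct) | COc1cc(O)cc(O)c1C(=O)CC(O)c1ccccc1 | intermediate (not isolated)
4 | cardamonin, (E)-1-(2,4-dihydroxy-6-methoxyphenyl)-3-phenylprop-2-en-1-one | COc1cc(O)cc(O)c1C(=O)/C=C/c1ccccc1 | intermediate
5 | methyl 3-(4-hydroxyphenyl)propanoate | COC(=O)CCc1ccc(O)cc1 | starting material
6 | methyl 3-[4-(tert-butyldimethylsilyloxy)phenyl]propanoate | COC(=O)CCc1ccc(O[Si](C)(C)C(C)(C)C)cc1 | intermediate
7 | 3-[4-(tert-butyldimethylsilyloxy)phenyl]propanal | O=CCCc1ccc(O[Si](C)(C)C(C)(C)C)cc1 | intermediate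
8 | (3R)-1-[4-(tert-butyldimethylsilyloxy)phenyl]hex-5-en-3-ol | C=CC[C@H](O)CCc1ccc(O[Si](C)(C)C(C)(C)C)cc1 | intermediate
9 | (3R)-3-(tert-butyldimethylsilyloxy)-1-[4-(tert-butyldimethylsilyloxy)phenyl]hex-5-ene | C=CC[C@H](O[Si](C)(C)C(C)(C)C)CCc1ccc(O[Si](C)(C)C(C)(C)C)cc1 | intermediate
10 | 4-(tert-butyldimethylsilyloxy)benzaldehyde | O=Cc1ccc(O[Si](C)(C)C(C)(C)C)cc1 | starting material
11 | racemic 1-[4-(tert-butyldimethylsilyloxy)phenyl]prop-2-en-1-ol | C=CC(O)c1ccc(O[Si](C)(C)C(C)(C)C)cc1 | intermediate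
12 | (1RS,2E,5R)-5-(tert-butyldimethylsilyloxy)-1,7-bis[4-(tert-butyldimethylsilyloxy)phenyl]hept-2-en-1-ol | OC(/C=C/C[C@H](O[Si](C)(C)C(C)(C)C)CCc1ccc(O[Si](C)(C)C(C)(C)C)cc1)c1ccc(O[Si](C)(C)C(C)(C)C)cc1 | intermediate
13 | (1RS,2E,5R)-5-(tert-butyldimethylsilyloxy)-1,7-bis(4-hydroxyphenyl)hept-2-en-1-ol | OC(/C=C/C[C@H](O[Si](C)(C)C(C)(C)C)CCc1ccc(O)cc1)c1ccc(O)cc1 | intermediate
14 | 4-[(2E,5R)-5-(tert-butyldimethylsilyloxy)-7-(4-hydroxyphenyl)hept-2-en-1-ylidene]cyclohexa-2,5-dien-1-one | O=C1C=CC(=C/C=C/C[C@H](O[Si](C)(C)C(C)(C)C)CCc2ccc(O)cc2)C=C1 | intermediate (not isolated)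
15 | (E)-1-{3-[(1R,2E,5R)-5-(tert-butyldimethylsilyloxy)-1,7-bis(4-hydroxyphenyl)hept-2-en-1-yl]-2,4-dihydroxy-6-methoxyphenyl}-3-phenylprop-2-en-1-one | COc1cc(O)c([C@H](/C=C/C[C@H](O[Si](C)(C)C(C)(C)C)CCc2ccc(O)cc2)c2ccc(O)cc2)c(O)c1C(=O)/C=C/c1ccccc1 | intermediate
16 | (E)-1-{2,4-dihydroxy-3-[(1R,2E,5R)-5-hydroxy-1,7-bis(4-hydroxyphenyl)hept-2-en-1-yl]-6-methoxyphenyl}-3-phenylprop-2-en-1-one | COc1cc(O)c([C@H](/C=C/C[C@H](O)CCc2ccc(O)cc2)c2ccc(O)cc2)c(O)c1C(=O)/C=C/c1ccccc1 | target

## Step count and risks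

Total step count: 10. Longest linear sequence: 8 steps (5 → 6 → 7 → 8 → 9 → 12 → 13 → 15 → 16).

The three steps most likely to fail:

**Step 9 (proposed new step).** The risks are 1,8-addition at C3, attack through C5' of ring A, and a low ratio at C1. The fallback uses only known chemistry, an aromatic Claisen rearrangement with 1,3-chirality transfer; it sets out from 12 (with 4 as the second partner) and comes back to the route at 16. Compound 12 is isomerised with Ph3SiOReO3 (2 mol%, Et2O, 0 °C; conjugation with the arene drives the 1,3-shift of the hydroxyl) to the allylic alcohol (1E,3RS,5R)-5-(TBS-oxy)-1,7-bis[4-(TBS-oxy)phenyl]hept-1-en-3-ol F1. MnO2 (CH2Cl2, rt) oxidises it to the enone (1E,5R)-5-(TBS-oxy)-1,7-bis[4-(TBS-oxy)phenyl]hept-1-en-3-one F2. Corey–Bakshi–Shibata reduction with BH3·SMe2 and (3aR)-1-methyl-3,3-diphenyltetrahydro-1H,3H-pyrrolo[1,2-c][1,3,2]oxazaborole (toluene, −40 °C) then gives the (1E,3S,5R)-allylic alcohol F3. Separately, cardamonin 4 is silylated at its unchelated 4'-hydroxyl (t-BuMe2SiCl, imidazole, CH2Cl2) to 4'-O-TBS-cardamonin F4. Mitsunobu coupling of F3 with the chelated 2'-OH of F4 (PPh3, diisopropyl azodicarboxylate, toluene, 0 °C) inverts C3 and gives the (3R)-2'-O-allyl aryl ether F5. Heating F5 with Eu(fod)3, europium tris(6,6,7,7,8,8,8-heptafluoro-2,2-dimethyl-3,5-octanedionate) (10 mol%, toluene, 80 °C), brings about the [3,3] shift through a chair transition state with the C4 chain equatorial. The only free ortho carbon is C3', and the new C3'–C1 bond forms on the allyl face from which oxygen leaves, so (3R) becomes (1R) with an E alkene, giving the tetrasilyl ether of the target, F6. HF·pyridine (THF/pyridine, 0 °C → rt) finally removes the four silyl groups and gives 16.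

**Step 7 (cross-metathesis).** The risks are isomerisation of 11 to the propiophenone, homodimers and E/Z mixtures. The fallback replaces metathesis by carbonyl chemistry; it sets out from 9 and comes back to the route at 12. Ozonolysis of 9 (O3, CH2Cl2, −78 °C; then PPh3) gives the aldehyde (3R)-3-(TBS-oxy)-5-[4-(TBS-oxy)phenyl]pentanal F7. A Wittig reaction with Ph3P=CHCHO (toluene, 80 °C) extends it to the (E)-enal (2E,5R)-5-(TBS-oxy)-7-[4-(TBS-oxy)phenyl]hept-2-enal F8. 1,2-Addition of 4-(t-BuMe2SiO)C6H4MgBr (THF, −78 °C) to F8 then gives 12.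

**Step 1 (direct Claisen–Schmidt on the unprotected dihydroxyacetophenone).** The risks are slow enolisation of the dianion, low yield and some cyclisation to the flavanone. The fallback changes the protecting-group strategy; it sets out from 1 and comes back to the route at 4. MeOCH2Cl with i-Pr2NEt (CH2Cl2, 0 °C) protects the unchelated 4-OH and gives 1-[2-hydroxy-6-methoxy-4-(methoxymethoxy)phenyl]ethan-1-one F9. Claisen–Schmidt condensation with 2 (KOH, EtOH, rt) now runs on a monoanion and gives 4'-O-(methoxymethyl)cardamonin F10. HCl in MeOH (40 °C) removes the acetal and gives 4.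

## Further compounds

F1 | step 9 | (1E,3RS,5R)-5-(tert-butyldimethylsilyloxy)-1,7-bis[4-(tert-butyldimethylsilyloxy)phenyl]hept-1-en-3-ol | CC(C)(C)[Si](C)(C)Oc1ccc(/C=C/C(O)C[C@H](O[Si](C)(C)C(C)(C)C)CCc2ccc(O[Si](C)(C)C(C)(C)C)cc2)cc1
F2 | step 9 | (1E,5R)-5-(tert-butyldimethylsilyloxy)-1,7-bis[4-(tert-butyldimethylsilyloxy)phenyl]hept-1-en-3-one | CC(C)(C)[Si](C)(C)Oc1ccc(/C=C/C(=O)C[C@H](O[Si](C)(C)C(C)(C)C)CCc2ccc(O[Si](C)(C)C(C)(C)C)cc2)cc1
F3 | step 9 | (1E,3S,5R)-5-(tert-butyldimethylsilyloxy)-1,7-bis[4-(tert-butyldimethylsilyloxy)phenyl]hept-1-en-3-ol | CC(C)(C)[Si](C)(C)Oc1ccc(/C=C/[C@@H](O)C[C@H](O[Si](C)(C)C(C)(C)C)CCc2ccc(O[Si](C)(C)C(C)(C)C)cc2)cc1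
F4 | step 9 | (E)-1-[4-(tert-butyldimethylsilyloxy)-2-hydroxy-6-methoxyphenyl]-3-phenylprop-2-en-1-one (4'-O-TBS-cardamonin) | COc1cc(O[Si](C)(C)C(C)(C)C)cc(O)c1C(=O)/C=C/c1ccccc1
F5 | step 9 | (E)-1-{2-[((1E,3R,5R)-5-(tert-butyldimethylsilyloxy)-1,7-bis[4-(tert-butyldimethylsilyloxy)phenyl]hept-1-en-3-yl)oxy]-4-(tert-butyldimethylsilyloxy)-6-methoxyphenyl}-3-phenylprop-2-en-1-one | COc1cc(O[Si](C)(C)C(C)(C)C)cc(O[C@@H](/C=C/c2ccc(O[Si](C)(C)C(C)(C)C)cc2)C[C@H](O[Si](C)(C)C(C)(C)C)CCc2ccc(O[Si](C)(C)C(C)(C)C)cc2)c1C(=O)/C=C/c1ccccc1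
F6 | step 9 | (E)-1-{3-[(1R,2E,5R)-5-(tert-butyldimethylsilyloxy)-1,7-bis[4-(tert-butyldimethylsilyloxy)phenyl]hept-2-en-1-yl]-4-(tert-butyldimethylsilyloxy)-2-hydroxy-6-methoxyphenyl}-3-phenylprop-2-en-1-one | COc1cc(O[Si](C)(C)C(C)(C)C)c([C@H](/C=C/C[C@H](O[Si](C)(C)C(C)(C)C)CCc2ccc(O[Si](C)(C)C(C)(C)C)cc2)c2ccc(O[Si](C)(C)C(C)(C)C)cc2)c(O)c1C(=O)/C=C/c1ccccc1
F7 | step 7 | (3R)-3-(tert-butyldimethylsilyloxy)-5-[4-(tert-butyldimethylsilyloxy)phenyl]pentanal | O=CC[C@H](O[Si](C)(C)C(C)(C)C)CCc1ccc(O[Si](C)(C)C(C)(C)C)cc1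
F8 | step 7 | (2E,5R)-5-(tert-butyldimethylsilyloxy)-7-[4-(tert-butyldimethylsilyloxy)phenyl]hept-2-enal | O=C/C=C/C[C@H](O[Si](C)(C)C(C)(C)C)CCc1ccc(O[Si](C)(C)C(C)(C)C)cc1
F9 | step 1 | 1-[2-hydroxy-6-methoxy-4-(methoxymethoxy)phenyl]ethan-1-one | CC(=O)c1c(O)cc(OCOC)cc1OC
F10 | step 1 | (E)-1-[2-hydroxy-6-methoxy-4-(methoxymethoxy)phenyl]-3-phenylprop-2-en-1-one | COCOc1cc(O)c(C(=O)/C=C/c2ccccc2)c(OC)c1
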